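What will Friday's flask hold at 270 h, with 60.0 mM of starting material, the limiting reagent by charge, against 400 mM of partner, and what orders lie behind it?

| setting | Wednesday's | Saturday's | Tuesday's | Thursday's | Friday's |
|---|---|---|---|---|---|
| starting material | 120 mM | 72.0 mM | 120 mM | 240 mM | 60.0 mM |
| partner | 132 mM | 84.0 mM | 200 mM | 132 mM | 400 mM |
| time |  |  |  |  | 270 h |

- Wednesday's run (time / h: [product] / mM): 11: 15.7; 17: 13.6; 27: 20.3; 43: 21.4; 68: 18.7; 110: 24.7; 170: 21.5; 270: 24.7
- Saturday's run (time / h: [product] / mM): 11: 8.1; 17: 9.8; 27: 11.1; 43: 17.7; 68: 17.3; 110: 19.2; 170: 18.7; 270: 17.7
- Tuesday's run (time / h: [product] / mM): 11: 16.6; 17: 16.7; 27: 20.9; 43: 21.3; 68: 26.0; 110: 25.3; 170: 26.1; 270: 28.0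
- Thursday's run (time / h: [product] / mM): 11: 18.7; 17: 15.5; 27: 24.5; 43: 20.5; 68: 25.9; 110: 27.1; 170: 27.1; 270: 27.4

(readings scatter by 2 mM)

- Overall: starting material + partner -> product.
- Constant volume, constant temperature.
- "The second partner" is partner.
- An order is taken over about fifteen percent of the charge, up and down.

1. the exponent of [partner] in the starting rate at the charge of the Wednesday's run (at the point where two percent of the starting material have become product)
2. the exponent of [starting material] in the starting rate at the charge of the Wednesday's run (at the point where two percent of the starting material have become product) (one fixed amount of product, the same in the runs compared)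
3. product in the Friday's run at 270 h, as a share of the starting material charged

At the bench I take the first reading over its time as the starting rate and compare flasks. Tuesday's first reading against Wednesday's, with more partner, gives an order of 0.134; Thursday's against Wednesday's, with more starting material, gives 0.252. But the rule breaks here. I call the mean of a run's last 3 readings its stall, P_s, and Wednesday's is 23.6 mM, so Wednesday's first reading is already 66.4 % of it. Those ratios compare approaches to the stall, not starts, and I commit to neither as an order.

The stall moves little from Wednesday's run to Thursday's and Tuesday's. Twice the starting material takes it to 27.2 mM in Thursday's run, and more partner takes it to 26.5 mM in Tuesday's. So I freeze it in one number, the stall exponent e: the power of the charge product S·R (starting material times partner) that P_s follows, here the mean of those two comparisons, 0.238. Each stall carries about 1.15 mM of scatter, so e is loose. Friday's S·R is 1.52 times Wednesday's, which gives me a stall of 26.1 mM, or 43.5 % of Friday's charge.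

The forecast says 40 %, within 30 % to 52 %, a little below mine, with orders 0.45 in partner and 0.4 in starting material. Its ground: “an approximately fixed turnover capacity”.

The flask gives 42.4 %, with orders 0.84 in partner and 0.60 in starting material, both higher than the forecast's.

    starting material ⇌ intermediate + by-product (0.5184 /h, 10.62 /M/h)
    intermediate + partner → product (0.4968 /M/h)
    2 partner → lost reagent (0.4356 /M/h)
    2 starting material → homo dimer (2.790 /M/h)

Friday's 42.4 % stands close to the 43.5 % that e gave. Two losses acting together hold it there: without the step to lost reagent Friday's product comes to 66.5 %, and without the step to homo dimer to 64.5 %. On Saturday's charge the same e gives a stall of 18.8 mM, or 26.1 % of that charge, and Saturday's run reaches a quarter of its charge at 248 h.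

(Readings and results are calculated with constants of no real substance, noise included.)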